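## Retrosynthetic overview

1. The target (15) ⇐ bis-MOM ether 14 ⇐ tetraene 12. One ruthenium-alkylidene operation closes the pyran ring of the chromene at its C3=C4 bond by ring-closing metathesis and converts both ring-A allyl groups into prenyl groups by cross-metathesis with 2-methyl-2-butene.
2. Enabling feature: on ring B, C4' and the C3' oxygen are ortho. A vinyl group on C4' and the vinyl group of a C3'–O–C(CH3)2–CH=CH2 ether therefore form a 1,7-diene that can only close to the six-membered 2H-pyran. The ring-A side chains are ArCH2–CH=C(CH3)2 units, i.e. allyl groups with the terminal CH2 exchanged.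
3. 12 ⇐ chalcone 10 (Algar–Flynn–Oyamada closure of ring C) ⇐ acetophenone 4 + aldehyde 9 (Claisen–Schmidt condensation).
4. 4 ⇐ phloroacetophenone 1 by O-allylation, double aromatic Claisen rearrangement and MOM protection. 9 ⇐ 4-bromo-3-hydroxybenzaldehyde 5 by Suzuki vinylation and palladium-catalysed O-(1,1-dimethylallyl)ation.
5. Ring order: rings A and B are purchased, ring C is formed in step 8, the pyran ring on ring B in step 9.

Key step: step 9

Assumption: where one step performs the same reaction at two equivalent sites of one molecule (steps 1, 2, 3, 10 and the second stage of step 9), the singly reacted species is treated as part of that one transformation and is not numbered. The target has no stereocentre; the only stereo-elements on the way are the E-enone of 10 and the transient racemic trans pair in 11.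

## Route

Step 1
Reactants: 1 1-(2,4,6-trihydroxyphenyl)ethanone
Product: 2 1-[2-hydroxy-4,6-bis(prop-2-en-1-yloxy)phenyl]ethanone
Conditions: allyl bromide (2.1 equiv), K2CO3, acetone, reflux
Reagents that add atoms: allyl bromide, C=CCBr
Why: Williamson O-allylation; the 4-OH and one ortho OH are alkylated, while the remaining ortho OH is held in a hydrogen bond to the acetyl carbonyl and should stay free.

Step 2
Reactants: 2 1-[2-hydroxy-4,6-bis(prop-2-en-1-yloxy)phenyl]ethanone
Product: 3 1-[2,4,6-trihydroxy-3,5-di(prop-2-en-1-yl)phenyl]ethanone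
Conditions: PhNEt2, 200 °C, sealed tube, Ar
Reagents that add atoms: none
Why: Two successive aromatic Claisen [3,3] rearrangements; C3 and C5 are the only open ring positions, so the ortho pathways and any para relay through a dienone converge on the 3,5-diallyl triol.

Step 3
Reactants: 3 1-[2,4,6-trihydroxy-3,5-di(prop-2-en-1-yl)phenyl]ethanone
Product: 4 1-[2-hydroxy-4,6-bis(methoxymethoxy)-3,5-di(prop-2-en-1-yl)phenyl]ethanone
Conditions: MOMCl (2.2 equiv), i-Pr2NEt, CH2Cl2, 0 °C to rt
Reagents that add atoms: chloromethyl methyl ether, COCCl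
Why: MOM protection of phenols by alkylation; 3 is symmetric, so the 4-OH and either ortho OH react and the last, carbonyl-chelated OH should remain for the later closure of ring C.

Step 4
Reactants: 5 4-bromo-3-hydroxybenzaldehyde
Product: 6 4-ethenyl-3-hydroxybenzaldehyde
Conditions: vinylboronic acid pinacol ester, PdCl2(dppf) (3 mol%), K2CO3, 1,4-dioxane/H2O, 80 °C
Reagents that add atoms: vinylboronic acid pinacol ester, C=CB1OC(C)(C)C(C)(C)O1
Why: Suzuki–Miyaura coupling of an aryl bromide activated by the para formyl group; free phenol and aldehyde are tolerated.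

Step 5
Reactants: 7 2-methylbut-3-en-2-ol
Product: 8 tert-butyl 2-methylbut-3-en-2-yl carbonate
Conditions: n-BuLi, THF, −78 °C; then Boc2O, −78 °C to rt
Reagents that add atoms: di-tert-butyl dicarbonate, CC(C)(C)OC(=O)OC(=O)OC(C)(C)C
Why: Acylation of the lithium alkoxide of a tertiary alcohol by the dicarbonate gives the mixed carbonate needed as the allyl donor.

Step 6
Reactants: 6 4-ethenyl-3-hydroxybenzaldehyde; 8 tert-butyl 2-methylbut-3-en-2-yl carbonate
Product: 9 4-ethenyl-3-[(2-methylbut-3-en-2-yl)oxy]benzaldehyde
Conditions: Pd(PPh3)4 (3 mol%), 4 Å molecular sieves, THF, 0 °C to rt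
Reagents that add atoms: none
Why: Decarboxylative Tsuji–Trost O-allylation; zerovalent palladium ionises 8 to a 1,1-dimethyl-π-allyl complex, which the phenoxide attacks at the more substituted terminus under kinetic control at low temperature, giving the tertiary aryl ether without Claisen rearrangement.

Step 7
Reactants: 4 1-[2-hydroxy-4,6-bis(methoxymethoxy)-3,5-di(prop-2-en-1-yl)phenyl]ethanone; 9 4-ethenyl-3-[(2-methylbut-3-en-2-yl)oxy]benzaldehyde
Product: 10 (E)-3-{4-ethenyl-3-[(2-methylbut-3-en-2-yl)oxy]phenyl}-1-[2-hydroxy-4,6-bis(methoxymethoxy)-3,5-di(prop-2-en-1-yl)phenyl]prop-2-en-1-one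
Conditions: KOH (aq.), EtOH, 0 °C to rt
Reagents that add atoms: none
Why: Claisen–Schmidt condensation of a methyl ketone with a non-enolisable aldehyde; elimination from the aldol should give the thermodynamically preferred E-enone, and room temperature keeps the tertiary allyl ether and the allyl groups unchanged.

Step 8
Reactants: 10 (E)-3-{4-ethenyl-3-[(2-methylbut-3-en-2-yl)oxy]phenyl}-1-[2-hydroxy-4,6-bis(methoxymethoxy)-3,5-di(prop-2-en-1-yl)phenyl]prop-2-en-1-one
Product: 12 2-{4-ethenyl-3-[(2-methylbut-3-en-2-yl)oxy]phenyl}-3-hydroxy-5,7-bis(methoxymethoxy)-6,8-di(prop-2-en-1-yl)-4H-chromen-4-one, via trans-dihydroflavonol 11 (not isolated)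
Conditions: 30% aq. H2O2, NaOH (aq.), MeOH/THF, 0 °C to rt
Reagents that add atoms: hydrogen peroxide, OO
Why: Algar–Flynn–Oyamada reaction; alkaline peroxide oxidises the 2'-hydroxychalcone with closure of ring C at the β-carbon to the racemic trans-dihydroflavonol 11 (aryl and OH diequatorial), which the same reagent dehydrogenates to the flavonol so that both stereocentres disappear, while nucleophilic HOO− leaves the isolated vinyl and allyl olefins alone.

Step 9
Reactants: 12 2-{4-ethenyl-3-[(2-methylbut-3-en-2-yl)oxy]phenyl}-3-hydroxy-5,7-bis(methoxymethoxy)-6,8-di(prop-2-en-1-yl)-4H-chromen-4-one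
Product: 14 2-(2,2-dimethyl-2H-chromen-7-yl)-3-hydroxy-5,7-bis(methoxymethoxy)-6,8-bis(3-methylbut-2-en-1-yl)-4H-chromen-4-one, via diallyl chromene flavonol 13 (not isolated)
Conditions: second-generation Grubbs catalyst (H2IMes)(PCy3)Cl2Ru=CHPh (5 mol%), 1,4-benzoquinone (10 mol%), CH2Cl2 (0.005 M), 40 °C; then, in the same flask, 2-methyl-2-butene (large excess) and a second 5 mol% of catalyst, 35 °C, sealed vessel
Reagents that add atoms: 2-methyl-2-butene, CC=C(C)C
Why: The ruthenium alkylidene exchanges onto the unhindered styrene CH=CH2 on ring B, and the resulting benzylidene undergoes intramolecular [2+2] cycloaddition and cycloreversion through a metallacyclobutane with the vinyl group on the quaternary ether carbon, forming the chromene C3=C4 bond with loss of ethene to give 13; after 2-methyl-2-butene is added, the same catalyst exchanges the terminal CH2 of each ring-A allyl group for C(CH3)2 with loss of propene. The closest known reaction types are ring-closing metathesis of 2-(allyloxy)styrenes to 2H-chromenes and allyl-to-prenyl cross-metathesis of C-allyl phenols with 2-methyl-2-butene. The one ring closed is the six-membered 2H-pyran, closed by ring-closing olefin metathesis of a 1,7-diene (counted through C4', C3', O and the CMe2 carbon), which can only give the cis ring olefin. No stereocentre is formed, and the new side-chain olefins carry two identical methyl groups, so no E/Z question arises. The step needs chemoselectivity (ring closure before the styrene is capped by the cross partner, cross-metathesis only at the allyl groups); this is secured by the ortho arrangement and the gem-dimethyl group that hold the two vinyl groups together, by running the dilute ring-closing stage before the cross partner is added, and by the neopentyl-type hindrance that keeps the O–CMe2–CH=CH2 olefin out of intermolecular metathesis. The products are a cis-disubstituted ring olefin next to a quaternary carbon and two trisubstituted olefins, all poor substrates for further metathesis, so the sequence should stop at 14; benzoquinone suppresses ruthenium-hydride migration of the allyl double bonds.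

Step 10
Reactants: 14 2-(2,2-dimethyl-2H-chromen-7-yl)-3-hydroxy-5,7-bis(methoxymethoxy)-6,8-bis(3-methylbut-2-en-1-yl)-4H-chromen-4-one
Product: 15 target
Conditions: 3 M aq. HCl, MeOH, rt to 40 °C
Reagents that add atoms: none
Why: Acid-catalysed cleavage of the two aryl MOM acetals by transacetalisation to methanol; mild acid at moderate temperature has close precedent on ortho-prenylphenol flavonoids and should leave the prenyl groups and the chromene intact.

## Compound list

1 | 1-(2,4,6-trihydroxyphenyl)ethanone (2',4',6'-trihydroxyacetophenone) | CC(=O)c1c(O)cc(O)cc1O | starting material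
2 | 1-[2-hydroxy-4,6-bis(prop-2-en-1-yloxy)phenyl]ethanone | CC(=O)c1c(O)cc(OCC=C)cc1OCC=C | intermediate
3 | 1-[2,4,6-trihydroxy-3,5-di(prop-2-en-1-yl)phenyl]ethanone | CC(=O)c1c(O)c(CC=C)c(O)c(CC=C)c1O | intermediate
4 | 1-[2-hydroxy-4,6-bis(methoxymethoxy)-3,5-di(prop-2-en-1-yl)phenyl]ethanone | CC(=O)c1c(O)c(CC=C)c(OCOC)c(CC=C)c1OCOC | intermediate
5 | 4-bromo-3-hydroxybenzaldehyde | O=Cc1ccc(Br)c(O)c1 | starting material
6 | 4-ethenyl-3-hydroxybenzaldehyde | O=Cc1ccc(C=C)c(O)c1 | intermediate
7 | 2-methylbut-3-en-2-ol | C=CC(C)(C)O | starting material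
8 | tert-butyl 2-methylbut-3-en-2-yl carbonate | C=CC(C)(C)OC(=O)OC(C)(C)C | intermediate
9 | 4-ethenyl-3-[(2-methylbut-3-en-2-yl)oxy]benzaldehyde | O=Cc1ccc(C=C)c(OC(C)(C)C=C)c1 | intermediate
10 | (E)-3-{4-ethenyl-3-[(2-methylbut-3-en-2-yl)oxy]phenyl}-1-[2-hydroxy-4,6-bis(methoxymethoxy)-3,5-di(prop-2-en-1-yl)phenyl]prop-2-en-1-one | C=CCc1c(O)c(C(=O)/C=C/c2ccc(C=C)c(OC(C)(C)C=C)c2)c(OCOC)c(CC=C)c1OCOC | intermediate
11 | racemic trans-2-{4-ethenyl-3-[(2-methylbut-3-en-2-yl)oxy]phenyl}-3-hydroxy-5,7-bis(methoxymethoxy)-6,8-di(prop-2-en-1-yl)-2,3-dihydro-4H-chromen-4-one ((2R,3R) enantiomer drawn) | C=Cc1ccc(cc1OC(C)(C)C=C)[C@@H]2[C@H](C(=O)c3c(OCOC)c(CC=C)c(OCOC)c(CC=C)c3O2)O | intermediate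
12 | 2-{4-ethenyl-3-[(2-methylbut-3-en-2-yl)oxy]phenyl}-3-hydroxy-5,7-bis(methoxymethoxy)-6,8-di(prop-2-en-1-yl)-4H-chromen-4-one | C=CCc1c(OCOC)c(CC=C)c2oc(-c3ccc(C=C)c(OC(C)(C)C=C)c3)c(O)c(=O)c2c1OCOC | intermediate
13 | 2-(2,2-dimethyl-2H-chromen-7-yl)-3-hydroxy-5,7-bis(methoxymethoxy)-6,8-di(prop-2-en-1-yl)-4H-chromen-4-one | C=CCc1c(OCOC)c(CC=C)c2oc(-c3ccc4c(c3)OC(C)(C)C=C4)c(O)c(=O)c2c1OCOC | intermediate
14 | 2-(2,2-dimethyl-2H-chromen-7-yl)-3-hydroxy-5,7-bis(methoxymethoxy)-6,8-bis(3-methylbut-2-en-1-yl)-4H-chromen-4-one | CC(C)=CCc1c(OCOC)c(CC=C(C)C)c2oc(-c3ccc4c(c3)OC(C)(C)C=C4)c(O)c(=O)c2c1OCOC | intermediate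
15 | 2-(2,2-dimethyl-2H-chromen-7-yl)-3,5,7-trihydroxy-6,8-bis(3-methylbut-2-en-1-yl)-4H-chromen-4-one | CC(C)=CCc1c(O)c(CC=C(C)C)c2oc(-c3ccc4c(c3)OC(C)(C)C=C4)c(O)c(=O)c2c1O | target

## Step count and risks

Total step count: 10 (step 5 prepares a reagent). Longest linear sequence: 7 steps (steps 1, 2, 3, 7, 8, 9, 10).

The three steps most likely to fail:

Step 9. The risk is that the two metathesis events interfere: the styrene terminus may be turned into an internal or chelated alkylidene before the ring closes, or ruthenium hydride may move the allyl double bonds into conjugation, so that ring closure and side-chain exchange do not both reach completion in one flask. The fallback moves the ring closure to the simplest substrate and separates it from the side-chain exchange. It sets out from 9, which is ring-closed alone (second-generation Grubbs catalyst, CH2Cl2, 40 °C) to 2,2-dimethyl-2H-chromene-7-carbaldehyde F1. Claisen–Schmidt condensation of F1 with acetophenone 4 (KOH, EtOH) should give the chromene chalcone F2. Algar–Flynn–Oyamada oxidation of F2 (alkaline H2O2), through the racemic trans-dihydroflavonol F3, should give 13, which is isolated here. A separate cross-metathesis of 13 with 2-methyl-2-butene returns to the route at 14.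

Step 8. The risk is attack of the phenoxide at the α-carbon instead of the β-carbon during the oxidative cyclisation (five-membered closure leading to an aurone), favoured by the twist that the 6'-OMOM group and the flanking allyl groups impose on the carbonyl. The fallback closes ring C before the oxygen is introduced, so that a five-membered ring can no longer form. It sets out from 10, which is cyclised by oxa-Michael addition (NaOAc, EtOH, 60 °C) to the racemic flavanone F4. Soft enolisation (TMSOTf, Et3N, CH2Cl2, −20 °C) should give the silyl enol ether F5. Rubottom oxidation (mCPBA, 1.0 equiv, NaHCO3, CH2Cl2, −30 °C, then dilute citric acid) should attack the electron-rich enol ether faster than the monosubstituted olefins, and from the face opposite the C2 aryl group, to give the trans-dihydroflavonol 11, isolated here. Dehydrogenation of 11 with alkaline H2O2 rejoins the route at 12.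

Step 10. The risk is acid-induced addition of the 5- or 7-hydroxyl group to the neighbouring prenyl double bond (chroman formation), or of methanol to the chromene, during MOM removal. The fallback puts the acid step before the prenyl groups exist. It sets out from 12, which is ring-closed without the cross partner (first stage of step 9 only), and 13 is isolated. MOM removal from 13 (HCl, MeOH) should give the diallyl triol F6, whose allyl groups do not cyclise under these conditions. Cross-metathesis of the unprotected F6 with 2-methyl-2-butene (second-generation Grubbs catalyst) then gives the target 15 directly as the last step.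

## Further compounds

F1 | step 9 | 2,2-dimethyl-2H-chromene-7-carbaldehyde | CC1(C)C=Cc2ccc(C=O)cc2O1
F2 | step 9 | (E)-3-(2,2-dimethyl-2H-chromen-7-yl)-1-[2-hydroxy-4,6-bis(methoxymethoxy)-3,5-di(prop-2-en-1-yl)phenyl]prop-2-en-1-one | C=CCc1c(O)c(C(=O)/C=C/c2ccc3C=CC(C)(C)Oc3c2)c(OCOC)c(CC=C)c1OCOC
F3 | step 9 | racemic trans-2-(2,2-dimethyl-2H-chromen-7-yl)-3-hydroxy-5,7-bis(methoxymethoxy)-6,8-di(prop-2-en-1-yl)-2,3-dihydro-4H-chromen-4-one ((2R,3R) enantiomer drawn) | CC1(C)C=Cc2ccc(cc2O1)[C@@H]3[C@H](C(=O)c4c(OCOC)c(CC=C)c(OCOC)c(CC=C)c4O3)O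
F4 | step 8 | racemic 2-{4-ethenyl-3-[(2-methylbut-3-en-2-yl)oxy]phenyl}-5,7-bis(methoxymethoxy)-6,8-di(prop-2-en-1-yl)-2,3-dihydro-4H-chromen-4-one ((2S) enantiomer drawn) | C=Cc1ccc(cc1OC(C)(C)C=C)[C@@H]2CC(=O)c3c(OCOC)c(CC=C)c(OCOC)c(CC=C)c3O2
F5 | step 8 | racemic 2-{4-ethenyl-3-[(2-methylbut-3-en-2-yl)oxy]phenyl}-5,7-bis(methoxymethoxy)-6,8-di(prop-2-en-1-yl)-4-(trimethylsilyloxy)-2H-chromene ((2S) enantiomer drawn) | C=Cc1ccc(cc1OC(C)(C)C=C)[C@@H]2C=C(O[Si](C)(C)C)c3c(OCOC)c(CC=C)c(OCOC)c(CC=C)c3O2
F6 | step 10 | 2-(2,2-dimethyl-2H-chromen-7-yl)-3,5,7-trihydroxy-6,8-di(prop-2-en-1-yl)-4H-chromen-4-one | C=CCc1c(O)c(CC=C)c2oc(-c3ccc4c(c3)OC(C)(C)C=C4)c(O)c(=O)c2c1O
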